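The dihydrofuran ring (O1–C2–C3–C3a–C7a) is cut at O1–C2 and C3–C3a. This exploits its polarity. C3 is a carbinol carbon (aldehyde level) and C2 is an O-bearing carbon beside a latent isopropenyl group, so C2–C3 is a 1,2-dielectrophile. C3a and O1 of the arene form a C,O-dinucleophile. In one operation an ortho-lithiated phenoxide adds to (S)-3,3-dimethyloxirane-2-carbaldehyde, and the phenoxide then opens the temporary epoxide ring 5-exo at C2. This (3+2) annulation closes the ring and sets both stereocentres. The cis-alcohol is esterified with inversion (Mitsunobu), and the liberated tertiary alcohol is dehydrated to the isopropenyl group.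

Key step: step 4

Remark: the target is read as the trans-(2R,3S)-dihydrobenzofuran whose enoate is Z (CH3 cis to the ester carbonyl, angelate-type). Benzofuran numbering (O1, C2, C3, C3a, C4–C7, C7a) is used throughout.

Step 1
Reactants: 1 3-methylbut-2-en-1-ol (prenol)
Product: 2 (R)-(3,3-dimethyloxiran-2-yl)methanol
Conditions: Ti(OiPr)4 (cat.), D-(−)-diisopropyl tartrate (cat.), t-BuOOH, 4 Å MS, CH2Cl2, −20 °C
Reagents that add atoms: tert-butyl hydroperoxide, CC(C)(C)OO
Why: Sharpless asymmetric epoxidation of an allylic alcohol, in which the D-(−)-tartrate delivers oxygen to the face that gives the (R)-epoxy alcohol and so fixes the absolute configuration of the later C2.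

Step 2
Reactants: 2 (R)-(3,3-dimethyloxiran-2-yl)methanol
Product: 3 (S)-3,3-dimethyloxirane-2-carbaldehyde
Conditions: TEMPO (cat.), PhI(OAc)2, CH2Cl2, 0 °C → rt
Reagents that add atoms: none
Why: Oxoammonium-mediated (TEMPO) alcohol oxidation stops at the aldehyde and leaves the epoxide and its configurationally robust stereocentre untouched, so only the CIP descriptor changes.

Step 3
Reactants: 4 1-(3-bromo-4-hydroxyphenyl)ethan-1-one (3'-bromo-4'-hydroxyacetophenone)
Product: 5 2-bromo-4-(2-methyl-1,3-dioxolan-2-yl)phenol
Conditions: HOCH2CH2OH, p-TsOH·H2O (cat.), toluene, reflux, Dean–Stark; NaHCO3 wash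
Reagents that add atoms: ethylene glycol, OCCO
Why: Acid-catalysed ketalisation with azeotropic removal of water masks the methyl ketone against the organolithium chemistry of step 4, and no stereocentre is involved.

Step 4
Reactants: 5 2-bromo-4-(2-methyl-1,3-dioxolan-2-yl)phenol; 3 (S)-3,3-dimethyloxirane-2-carbaldehyde
Product: 9 1-[(2S,3R)-3-hydroxy-2-(2-hydroxypropan-2-yl)-2,3-dihydro-1-benzofuran-5-yl]ethan-1-one (cis-diol), via dilithiated phenoxide 6 (not isolated), via anti epoxy alcohol 7 (not isolated), via cis-diol ketal 8 (not isolated)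
Conditions: n-BuLi (2.1 equiv), Et2O, 0 °C → rt; 3, THF, −78 °C; MeOH, −78 °C → rt; 1 M aq HCl, THF, 0 °C
Reagents that add atoms: water, O
Why: Deprotonation and Br/Li exchange give the C,O-dianion 6, whose aryl carbon adds to the aldehyde of 3 at −78 °C faster than to the epoxide; after the methanol quench only the phenol stays ionised, its oxygen opens the epoxide at C2 by SN2, and the acidic work-up unmasks the ketone. The closest known reaction types are aryllithium 1,2-addition to α,β-epoxy aldehydes, the base-induced cyclisation of ortho-(epoxyprenyl)phenols to 2-(2-hydroxypropan-2-yl)dihydrobenzofurans and, for the overall dinucleophile/1,2-dielectrophile logic, the interrupted Feist–Bénary reaction. The one ring that is closed, the dihydrofuran, forms by a 5-exo-tet epoxide opening. C3 is controlled by Cornforth/polar Felkin–Anh addition (C=O anti to the epoxide C–O bond, attack past the epoxide hydrogen, the CMe2 terminus and its cis-methyl group blocking the other flank, THF disfavouring a lithium chelate), which should favour anti epoxy alcohol 7, while C2 is controlled by clean inversion at the epoxide carbon set in step 1, so that anti-7 maps onto the cis-(2S,3R) diol. The step needs 5-exo over 6-endo opening and phenoxide over alkoxide attack (Payne rearrangement): the basic medium, free of strong Lewis acid, directs attack to the less substituted epoxide carbon, and the pKa gap in methanol keeps the secondary alcohol protonated. Because C2 is fixed independently of C3, material epimeric at C3 remains usable.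

Step 5
Reactants: 10 (E)-but-2-enal (crotonaldehyde)
Product: 12 (Z)-2-bromobut-2-enal, via 2,3-dibromobutanal 11 (not isolated)
Conditions: Br2, CH2Cl2, 0 °C; Et3N, 0 °C → rt
Reagents that add atoms: bromine, BrBr
Why: Electrophilic bromination of the enal followed by amine-induced dehydrobromination (loss of the acidic α-H and the β-bromide) gives the thermodynamically preferred (Z)-α-bromoenal, in which CH3 stays trans to CHO and is therefore cis to Br.

Step 6
Reactants: 12 (Z)-2-bromobut-2-enal
Product: 13 (Z)-2-bromobut-2-en-1-ol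
Conditions: NaBH4, MeOH, 0 °C
Reagents that add atoms: none
Why: Borohydride 1,2-reduction of the aldehyde leaves the trisubstituted bromoalkene and its geometry unaffected.

Step 7
Reactants: 13 (Z)-2-bromobut-2-en-1-ol
Product: 15 (Z)-2-(hydroxymethyl)but-2-enoic acid, via dilithio alkenyl alkoxide 14 (not isolated)
Conditions: t-BuLi (3.1 equiv), Et2O, −78 °C; CO2, −78 → 0 °C; 1 M aq HCl
Reagents that add atoms: carbon dioxide, O=C=O
Why: Deprotonation and stereoretentive Br/Li exchange give a configurationally stable alkenyllithium that is carboxylated with retention, so that CO2H takes the place of Br cis to CH3 (Z geometry).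

Step 8
Reactants: 15 (Z)-2-(hydroxymethyl)but-2-enoic acid
Product: 16 (Z)-2-(acetoxymethyl)but-2-enoic acid
Conditions: Ac2O, pyridine, CH2Cl2, 0 °C → rt; H2O work-up
Reagents that add atoms: acetic anhydride, CC(=O)OC(C)=O
Why: Standard O-acetylation of the primary allylic alcohol, in which any mixed anhydride formed at the acid is hydrolysed on aqueous work-up and the alkene geometry is untouched.

Step 9
Reactants: 9 1-[(2S,3R)-3-hydroxy-2-(2-hydroxypropan-2-yl)-2,3-dihydro-1-benzofuran-5-yl]ethan-1-one; 16 (Z)-2-(acetoxymethyl)but-2-enoic acid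
Product: 17 (2S,3S)-5-acetyl-2-(2-hydroxypropan-2-yl)-2,3-dihydro-1-benzofuran-3-yl (Z)-2-(acetoxymethyl)but-2-enoate (trans)
Conditions: PPh3, DIAD (premixed, 0 °C), then 16 and 9, toluene, 0 °C → rt
Reagents that add atoms: none
Why: In this Mitsunobu esterification only the secondary benzylic C3–OH is activated (the tertiary alcohol is inert, and the 5-acetyl group para to O1 disfavours ionisation), and the carboxylate of 16 displaces it by SN2 from the face opposite the bulky C2 substituent, which inverts C3 from R to S (cis to trans) and preserves the Z-enoate because the acid is never activated at its carbonyl group.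

Step 10
Reactants: 17 (2S,3S)-5-acetyl-2-(2-hydroxypropan-2-yl)-2,3-dihydro-1-benzofuran-3-yl (Z)-2-(acetoxymethyl)but-2-enoate
Product: 18 (2R,3S)-5-acetyl-2-(prop-1-en-2-yl)-2,3-dihydro-1-benzofuran-3-yl (Z)-2-(acetoxymethyl)but-2-enoate (target)
Conditions: Burgess reagent (methyl N-(triethylammoniosulfonyl)carbamate), toluene, 50 °C
Reagents that add atoms: none
Why: Burgess dehydration (syn-elimination of a tertiary sulfamate ester) under nearly neutral conditions should remove one of the six unhindered methyl hydrogens rather than the single ring C2–H, giving the isopropenyl group without touching C2, C3 or the esters, and the C2 descriptor changes from S to R only through CIP priorities.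

Compound list
1 | 3-methylbut-2-en-1-ol (prenol) | CC(C)=CCO | starting material
2 | (R)-(3,3-dimethyloxiran-2-yl)methanol | OC[C@H]1OC1(C)C | intermediate
3 | (S)-3,3-dimethyloxirane-2-carbaldehyde | O=C[C@H]1OC1(C)C | intermediate
4 | 1-(3-bromo-4-hydroxyphenyl)ethan-1-one | CC(=O)c1ccc(O)c(Br)c1 | starting material
5 | 2-bromo-4-(2-methyl-1,3-dioxolan-2-yl)phenol | CC1(OCCO1)c1ccc(O)c(Br)c1 | intermediate
6 | lithium 2-lithio-4-(2-methyl-1,3-dioxolan-2-yl)phenoxide (not isolated) | CC1(OCCO1)c1ccc(O[Li])c([Li])c1 | intermediate
7 | 2-{(R)-[(2R)-3,3-dimethyloxiran-2-yl](hydroxy)methyl}-4-(2-methyl-1,3-dioxolan-2-yl)phenol, anti epoxy alcohol (not isolated) | O[C@H](c1cc(ccc1O)C1(C)OCCO1)[C@H]1OC1(C)C | intermediate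
8 | (2S,3R)-2-(2-hydroxypropan-2-yl)-5-(2-methyl-1,3-dioxolan-2-yl)-2,3-dihydro-1-benzofuran-3-ol (not isolated) | CC(C)(O)[C@H]1Oc2ccc(cc2[C@H]1O)C1(C)OCCO1 | intermediate
9 | 1-[(2S,3R)-3-hydroxy-2-(2-hydroxypropan-2-yl)-2,3-dihydro-1-benzofuran-5-yl]ethan-1-one (cis-diol) | CC(C)(O)[C@H]1Oc2ccc(C(C)=O)cc2[C@H]1O | intermediate
10 | (E)-but-2-enal (crotonaldehyde) | C/C=C/C=O | starting material
11 | 2,3-dibromobutanal (racemic, not isolated) | CC(Br)C(Br)C=O | intermediate
12 | (Z)-2-bromobut-2-enal | C/C=C(\Br)C=O | intermediate
13 | (Z)-2-bromobut-2-en-1-ol | C/C=C(\Br)CO | intermediate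
14 | lithium (Z)-2-lithiobut-2-en-1-olate (not isolated) | C/C=C(\[Li])CO[Li] | intermediate
15 | (Z)-2-(hydroxymethyl)but-2-enoic acid | C/C=C(\C(=O)O)CO | intermediate
16 | (Z)-2-(acetoxymethyl)but-2-enoic acid | C/C=C(\C(=O)O)COC(C)=O | intermediate
17 | (2S,3S)-5-acetyl-2-(2-hydroxypropan-2-yl)-2,3-dihydro-1-benzofuran-3-yl (Z)-2-(acetoxymethyl)but-2-enoate | CC(C)(O)[C@H]1Oc2ccc(C(C)=O)cc2[C@@H]1OC(=O)/C(=C\C)COC(C)=O | intermediate
18 | (2R,3S)-5-acetyl-2-(prop-1-en-2-yl)-2,3-dihydro-1-benzofuran-3-yl (Z)-2-(acetoxymethyl)but-2-enoate | C=C(C)[C@H]1Oc2ccc(C(C)=O)cc2[C@@H]1OC(=O)/C(=C\C)COC(C)=O | target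

Total step count: 10.
Longest linear sequence: 6 steps (10 → 12 → 13 → 15 → 16 → 17 → 18). The arm from 1 reaches 18 in 5 steps.

Steps most likely to fail

Step 4. The addition of 6 to 3 may show poor facial selectivity, because a lithium chelate can compete with the Cornforth arrangement. Much of the material would then be epimeric at C3. The fallback sets out from 5 and 3 as in step 4 but gives up control of C3. The C3 epimers are separated by chromatography, and the cis-diol 9 continues through step 9. The trans-diol 1-[(2S,3S)-3-hydroxy-2-(2-hydroxypropan-2-yl)-2,3-dihydro-1-benzofuran-5-yl]ethan-1-one F1 has the same C2 and already the final C3 configuration, so it is esterified with retention. For this, 16 is converted with 2,4,6-trichlorobenzoyl chloride and Et3N into (Z)-2-(acetoxymethyl)but-2-enoic 2,4,6-trichlorobenzoic anhydride F2. F2 acylates the secondary hydroxyl of F1 in toluene at 80 °C without a nucleophilic catalyst, which is the Yamaguchi-type protocol used for angelate-type esters. Both branches come back to the route at 17.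

Step 9. Activation of the hindered cis-alcohol and displacement by the weakly acidic enoic acid may be slow. Elimination across C2–C3 with aromatisation to the benzofuran, partial ionisation at C3, or phosphine-induced isomerisation of the Z-enoate could then take over. The fallback sets out from 9 and separates inversion from introduction of the sensitive acid. Mitsunobu inversion with the more acidic 4-nitrobenzoic acid gives (2S,3S)-5-acetyl-2-(2-hydroxypropan-2-yl)-2,3-dihydro-1-benzofuran-3-yl 4-nitrobenzoate F3. Methanolysis (K2CO3, MeOH) releases the trans-diol F1. F1 is acylated with retention by the mixed anhydride F2 as described above. The fallback comes back to the route at 17.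

Step 10. During dehydration the C3 carboxylate may be lost with aromatisation to the benzofuran. The allylic acetate or Z-enoate may be scrambled, or proton loss may occur at C2 instead of at a methyl group. The fallback sets out from 9 and moves the dehydration ahead of the esterification.
- Selective silylation of the secondary alcohol (TESCl, imidazole) gives 1-[(2S,3R)-2-(2-hydroxypropan-2-yl)-3-(triethylsilyloxy)-2,3-dihydro-1-benzofuran-5-yl]ethan-1-one F4.
- Burgess dehydration of this ester-free substrate, whose silyl ether is a poor leaving group, gives 1-[(2R,3R)-2-(prop-1-en-2-yl)-3-(triethylsilyloxy)-2,3-dihydro-1-benzofuran-5-yl]ethan-1-one F5.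
- HF·pyridine removes the silyl group to give the cis-alcohol 1-[(2R,3R)-3-hydroxy-2-(prop-1-en-2-yl)-2,3-dihydro-1-benzofuran-5-yl]ethan-1-one F6.
- Mitsunobu esterification of F6 with 16 (inversion at C3) comes back to the route at 18.

Further compounds
F1 | step 4 | 1-[(2S,3S)-3-hydroxy-2-(2-hydroxypropan-2-yl)-2,3-dihydro-1-benzofuran-5-yl]ethan-1-one (trans-diol) | CC(C)(O)[C@H]1Oc2ccc(C(C)=O)cc2[C@@H]1O
F2 | step 4 | (Z)-2-(acetoxymethyl)but-2-enoic 2,4,6-trichlorobenzoic anhydride | O=C(OC(=O)/C(=C\C)COC(C)=O)c1c(Cl)cc(Cl)cc1Cl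
F3 | step 9 | (2S,3S)-5-acetyl-2-(2-hydroxypropan-2-yl)-2,3-dihydro-1-benzofuran-3-yl 4-nitrobenzoate | CC(C)(O)[C@H]1Oc2ccc(C(C)=O)cc2[C@@H]1OC(=O)c1ccc(cc1)[N+](=O)[O-]
F4 | step 10 | 1-[(2S,3R)-2-(2-hydroxypropan-2-yl)-3-(triethylsilyloxy)-2,3-dihydro-1-benzofuran-5-yl]ethan-1-one | CC(C)(O)[C@H]1Oc2ccc(C(C)=O)cc2[C@H]1O[Si](CC)(CC)CC
F5 | step 10 | 1-[(2R,3R)-2-(prop-1-en-2-yl)-3-(triethylsilyloxy)-2,3-dihydro-1-benzofuran-5-yl]ethan-1-one | C=C(C)[C@H]1Oc2ccc(C(C)=O)cc2[C@H]1O[Si](CC)(CC)CC
F6 | step 10 | 1-[(2R,3R)-3-hydroxy-2-(prop-1-en-2-yl)-2,3-dihydro-1-benzofuran-5-yl]ethan-1-one (cis-alcohol) | C=C(C)[C@H]1Oc2ccc(C(C)=O)cc2[C@H]1O
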